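**Retrosynthetic overview** (benzofuran numbering O1, C2, C3, C3a, C4–C7, C7a; ring A is the benzo ring)
- Last disconnection: the seven O–methyl bonds (global demethylation of the heptamethyl ether).
- Dihydrofuran ring: opened at O1–C7a to a (1S,2S)-1,2,2-triarylethanol that carries fluorine on C7a. In the same flask this alcohol comes from the racemic C2 ketone by transfer hydrogenation with dynamic kinetic resolution, so one operation sets C2 and C3 and closes the only ring that has to be made.
- Enabling feature: C3 is a methine held between C2, C3a of ring A and the 3,5-dioxygenated aryl ring, so with C2 as a carbonyl its hydrogen is acidic and C3 is stereolabile. C7a is the ring A carbon ortho to C3a, five atoms from the C2 oxygen, and the other ortho carbon, C4, already bears its oxygen.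
- Ketone: the C3–C3a and C3–aryl bonds are cut by two successive palladium-catalysed α-arylations of 3',4'-dimethoxyacetophenone (ring A aryl triflate, then 1-bromo-3,5-dimethoxybenzene).
- Ring A triflate: from 5-fluorovanillin (F = leaving group on C7a, OMe = C4 oxygen, OH = handle at C3a, CHO = C6) by Horner–Wadsworth–Emmons olefination and triflation. All four benzene rings are bought; the dihydrofuran is the last and only ring formed.

Key step: step 5

Remark on the chemistry: the SMILES is read as the trans-(2S,3S) isomer, and all seven phenols are carried as methyl ethers until the last step.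

**Step 1**
Reactants: 1 5-fluorovanillin (3-fluoro-4-hydroxy-5-methoxybenzaldehyde); 2 diethyl (3,4-dimethoxybenzyl)phosphonate
Product: 3 (E)-4-[2-(3,4-dimethoxyphenyl)ethenyl]-2-fluoro-6-methoxyphenol
Conditions: t-BuOK (3 equiv), DMF, 0 °C to rt; aq. HCl work-up
Reagents that add atoms: none
Why: Horner–Wadsworth–Emmons olefination of the aldehyde with the benzylic phosphonate anion should give the (E)-stilbene, the phenol being carried through as its phenoxide by the excess base.

**Step 2**
Reactants: 3 (E)-4-[2-(3,4-dimethoxyphenyl)ethenyl]-2-fluoro-6-methoxyphenol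
Product: 4 4-[(E)-2-(3,4-dimethoxyphenyl)ethenyl]-2-fluoro-6-methoxyphenyl trifluoromethanesulfonate
Conditions: Tf2O, pyridine, CH2Cl2, 0 °C
Reagents that add atoms: trifluoromethanesulfonic anhydride, O=S(=O)(OS(=O)(=O)C(F)(F)F)C(F)(F)F
Why: O-sulfonylation of the phenol turns the ring A carbon that becomes C3a into a cross-coupling electrophile without touching the stilbene or the C–F bond.

**Step 3**
Reactants: 4 4-[(E)-2-(3,4-dimethoxyphenyl)ethenyl]-2-fluoro-6-methoxyphenyl trifluoromethanesulfonate; 5 3',4'-dimethoxyacetophenone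
Product: 6 1-(3,4-dimethoxyphenyl)-2-{4-[(E)-2-(3,4-dimethoxyphenyl)ethenyl]-2-fluoro-6-methoxyphenyl}ethan-1-one
Conditions: Pd(OAc)2 (cat.), XPhos, K3PO4, toluene, 90 °C
Reagents that add atoms: none
Why: Palladium-catalysed ketone α-arylation (oxidative addition of zerovalent palladium into the C–OTf bond, enolate binding, C–C reductive elimination) should stop after one arylation because of the bulky biarylphosphine and the di-ortho-substituted aryl group, and the C–F bond is inert.

**Step 4**
Reactants: 6 1-(3,4-dimethoxyphenyl)-2-{4-[(E)-2-(3,4-dimethoxyphenyl)ethenyl]-2-fluoro-6-methoxyphenyl}ethan-1-one; 7 1-bromo-3,5-dimethoxybenzene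
Product: 8 rac-1-(3,4-dimethoxyphenyl)-2-(3,5-dimethoxyphenyl)-2-{4-[(E)-2-(3,4-dimethoxyphenyl)ethenyl]-2-fluoro-6-methoxyphenyl}ethan-1-one
Conditions: Pd(dba)2 (cat.), P(t-Bu)3, NaOt-Bu, toluene, 70 °C
Reagents that add atoms: none
Why: A second ketone α-arylation of the same type (deoxybenzoin to 1,2,2-triarylethanone) should take only the C–Br bond of 7 and forms C3 as a racemic, base-labile stereocentre that step 5 resolves dynamically.

**Step 5**
Reactants: 8 rac-1-(3,4-dimethoxyphenyl)-2-(3,5-dimethoxyphenyl)-2-{4-[(E)-2-(3,4-dimethoxyphenyl)ethenyl]-2-fluoro-6-methoxyphenyl}ethan-1-one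
Product: 10 (2S,3S)-2-(3,4-dimethoxyphenyl)-3-(3,5-dimethoxyphenyl)-6-[(E)-2-(3,4-dimethoxyphenyl)ethenyl]-4-methoxy-2,3-dihydro-1-benzofuran, via (1S,2S)-triarylethanol 9 (not isolated)
Conditions: RuCl[(S,S)-TsDPEN](p-cymene) (cat.), HCO2H/Et3N (1:2), DMF, 40 °C; then evaporation; t-BuOK, 18-crown-6, THF, 60 °C
Reagents that add atoms: none
Why: Proposed new method: Noyori–Ikariya transfer hydrogenation of the aryl ketone (outer-sphere transfer of Ru–H and N–H) is run while Et3N enolises the C3–H that lies between the carbonyl group and two aryl rings, so the enantiomers of 8 interconvert during reduction, and the potassium alkoxide then made from 9 attacks C7a of ring A and expels fluoride; the closest known reactions are the transfer-hydrogenation dynamic kinetic resolution of α-aryl ketones (2-arylcycloalkanones, benzoins) and the intramolecular SNAr O-arylation of 2-(2-fluoroaryl)ethanols to 2,3-dihydrobenzofurans, neither shown so far on a 1,2,2-triarylethanone with two different aryl groups on C3. The dihydrofuran ring closes by a 5-exo-trig addition–elimination at C7a that forms the O1–C7a bond and leaves C2 and C3 untouched, so their configurations are retained. C2 is set by the (S,S)-ligand, which should deliver hydride to the ketone face that gives the (S)-carbinol, as with other aryl alkyl ketones. C3 is set by substrate–catalyst matching: only (S)-8 offers that face in a Felkin–Anh arrangement with the twisted 2,6-disubstituted ring A anti to the incoming hydride, so it should be reduced faster than its enantiomer while epimerisation refills it, giving the (1S,2S) alcohol whose ring closure places the two aryl groups trans. The step needs chemoselectivity for C=O over the stilbene C=C, secured by the polar hydride transfer, and a single site of substitution, secured because ring A has only one C–F bond, held five atoms from the alkoxide oxygen, while C4 is blocked as OMe.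

**Step 6**
Reactants: 10 (2S,3S)-2-(3,4-dimethoxyphenyl)-3-(3,5-dimethoxyphenyl)-6-[(E)-2-(3,4-dimethoxyphenyl)ethenyl]-4-methoxy-2,3-dihydro-1-benzofuran
Product: 11 5-[(2S,3S)-2-(3,4-dihydroxyphenyl)-6-[(E)-2-(3,4-dihydroxyphenyl)ethenyl]-4-hydroxy-2,3-dihydro-1-benzofuran-3-yl]benzene-1,3-diol (target)
Conditions: BBr3 (excess), CH2Cl2, −78 °C to rt; then MeOH/H2O
Reagents that add atoms: none
Why: Lewis-acid cleavage of the seven aryl methyl ethers (boron coordination, SN2 attack of bromide at methyl) should free all phenols; C3 is untouched and the trans arrangement is the thermodynamic one, so any reversible ionisation at C2 should not erode it.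

**Compound list**
1 | 5-fluorovanillin (3-fluoro-4-hydroxy-5-methoxybenzaldehyde) | COc1cc(C=O)cc(F)c1O | starting material
2 | diethyl (3,4-dimethoxybenzyl)phosphonate | CCOP(=O)(Cc1ccc(OC)c(OC)c1)OCC | starting material
3 | (E)-4-[2-(3,4-dimethoxyphenyl)ethenyl]-2-fluoro-6-methoxyphenol | COc1cc(/C=C/c2ccc(OC)c(OC)c2)cc(F)c1O | intermediate
4 | 4-[(E)-2-(3,4-dimethoxyphenyl)ethenyl]-2-fluoro-6-methoxyphenyl trifluoromethanesulfonate | COc1cc(/C=C/c2ccc(OC)c(OC)c2)cc(F)c1OS(=O)(=O)C(F)(F)F | intermediate
5 | 3',4'-dimethoxyacetophenone | CC(=O)c1ccc(OC)c(OC)c1 | starting material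
6 | 1-(3,4-dimethoxyphenyl)-2-{4-[(E)-2-(3,4-dimethoxyphenyl)ethenyl]-2-fluoro-6-methoxyphenyl}ethan-1-one | COc1ccc(cc1OC)C(=O)Cc1c(F)cc(/C=C/c2ccc(OC)c(OC)c2)cc1OC | intermediate
7 | 1-bromo-3,5-dimethoxybenzene | COc1cc(Br)cc(OC)c1 | starting material
8 | rac-1-(3,4-dimethoxyphenyl)-2-(3,5-dimethoxyphenyl)-2-{4-[(E)-2-(3,4-dimethoxyphenyl)ethenyl]-2-fluoro-6-methoxyphenyl}ethan-1-one (racemic at the diaryl carbon) | COc1ccc(cc1OC)C(=O)C(c1cc(OC)cc(OC)c1)c1c(F)cc(/C=C/c2ccc(OC)c(OC)c2)cc1OC | intermediate
9 | (1S,2S)-1-(3,4-dimethoxyphenyl)-2-(3,5-dimethoxyphenyl)-2-{4-[(E)-2-(3,4-dimethoxyphenyl)ethenyl]-2-fluoro-6-methoxyphenyl}ethan-1-ol | COc1cc(OC)cc(c1)[C@@H](c1c(F)cc(/C=C/c2ccc(OC)c(OC)c2)cc1OC)[C@H](O)c1ccc(OC)c(OC)c1 | intermediate (not isolated)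
10 | (2S,3S)-2-(3,4-dimethoxyphenyl)-3-(3,5-dimethoxyphenyl)-6-[(E)-2-(3,4-dimethoxyphenyl)ethenyl]-4-methoxy-2,3-dihydro-1-benzofuran (trans) | COc1cc(OC)cc([C@H]2c3c(OC)cc(/C=C/c4ccc(OC)c(OC)c4)cc3O[C@@H]2c2ccc(OC)c(OC)c2)c1 | intermediate
11 | 5-[(2S,3S)-2-(3,4-dihydroxyphenyl)-6-[(E)-2-(3,4-dihydroxyphenyl)ethenyl]-4-hydroxy-2,3-dihydro-1-benzofuran-3-yl]benzene-1,3-diol | Oc1cc(O)cc([C@H]2c3c(O)cc(/C=C/c4ccc(O)c(O)c4)cc3O[C@@H]2c2ccc(O)c(O)c2)c1 | target

**Step count and risks**
Total step count: 6. Longest linear sequence: 6 steps (1 to 11).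

Steps most likely to fail:

1. Step 5. Three processes could defeat it: reduction outrunning the epimerisation of C3, or a mismatched catalyst–substrate preference, either of which lowers diastereo- and enantiopurity; slow hydride transfer to the hindered, electron-rich ketone; and base-induced C2–C3 retro-addition or β-elimination at C3 during ring closure. The fallback sets out from 8 and uses classical resolution. Substrate-controlled Felkin–Anh reduction with NaBH4 (MeOH/THF, 0 °C) should give the racemic (1S*,2S*)-1,2,2-triarylethanol F1. Steglich esterification with (S)-O-methylmandelic acid (DCC, DMAP) and separation of the two diastereomeric esters should give the (S)-O-methylmandelate of the (1S,2S)-alcohol F2. Saponification with LiOH brings the route back at 9, now isolated, which is closed to 10 under the second-stage conditions of step 5.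

2. Step 4. Reductive elimination at the congested C3 may be slow, so that 7 is merely reduced, and the hot sodium enolate may attack the neighbouring C–F bond through oxygen. The fallback sets out from 6 and is a metal-free arylation at room temperature. The potassium enolate of 6 (t-BuOK, THF, 0 °C) is treated with (3,5-dimethoxyphenyl)(2,4,6-trimethoxyphenyl)iodonium 4-methylbenzenesulfonate F3, which would be made from 1-iodo-3,5-dimethoxybenzene, mCPBA and TsOH followed by 1,3,5-trimethoxybenzene. Ligand coupling on iodine should transfer the 3,5-dimethoxyphenyl group, the trimethoxyphenyl group staying on iodine, and the route is rejoined at 8.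

3. Step 6. Demethylation of seven ethers may stop part-way, and the catechol-rich product may oxidise in air during chromatographic isolation. The fallback sets out from 10 and isolates the product as a derivative. The crude BBr3 product is acetylated (Ac2O, pyridine, DMAP) to the heptaacetate of the target F4, which is purified on silica, partly methylated fractions being returned to BBr3. Transesterification with K2CO3 in degassed MeOH under argon then releases 11.

**Further compounds**
F1 | step 5 | racemic (1S*,2S*)-1-(3,4-dimethoxyphenyl)-2-(3,5-dimethoxyphenyl)-2-{4-[(E)-2-(3,4-dimethoxyphenyl)ethenyl]-2-fluoro-6-methoxyphenyl}ethan-1-ol (both enantiomers) | COc1cc(OC)cc(c1)[C@@H](c1c(F)cc(/C=C/c2ccc(OC)c(OC)c2)cc1OC)[C@H](O)c1ccc(OC)c(OC)c1.COc1cc(OC)cc(c1)[C@H](c1c(F)cc(/C=C/c2ccc(OC)c(OC)c2)cc1OC)[C@@H](O)c1ccc(OC)c(OC)c1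
F2 | step 5 | (1S,2S)-1-(3,4-dimethoxyphenyl)-2-(3,5-dimethoxyphenyl)-2-{4-[(E)-2-(3,4-dimethoxyphenyl)ethenyl]-2-fluoro-6-methoxyphenyl}ethyl (S)-2-methoxy-2-phenylacetate | COc1cc(OC)cc(c1)[C@@H](c1c(F)cc(/C=C/c2ccc(OC)c(OC)c2)cc1OC)[C@H](OC(=O)[C@@H](OC)c1ccccc1)c1ccc(OC)c(OC)c1
F3 | step 4 | (3,5-dimethoxyphenyl)(2,4,6-trimethoxyphenyl)iodonium 4-methylbenzenesulfonate | COc1cc(OC)cc([I+]c2c(OC)cc(OC)cc2OC)c1.Cc1ccc(cc1)S(=O)(=O)[O-]
F4 | step 6 | heptaacetate of the target, (2S,3S)-trans | CC(=O)Oc1cc(OC(C)=O)cc([C@H]2c3c(OC(C)=O)cc(/C=C/c4ccc(OC(C)=O)c(OC(C)=O)c4)cc3O[C@@H]2c2ccc(OC(C)=O)c(OC(C)=O)c2)c1
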